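**Assumption:** the target, 2-heptacosyl-5,7-dihydroxy-4H-chromen-4-one (C36H60O4), has no stereocentre and no stereogenic double bond, so there is no configuration to set.

## Retrosynthetic overview

1. O1–C2 disconnection: the pyranone is opened to the 1-(2,4,6-trihydroxyphenyl)-1,3-diketone (cyclodehydration in the forward sense; the only ring formed, the benzene ring is bought).
2. Key C3–C4 disconnection with both partners in reversed polarity: the formyl carbon of phloroglucinaldehyde acts as an acyl anion equivalent (acyl–Rh(III) from phenol-directed C–H activation), and the α-carbon of a C29 methyl ketone acts as an enolonium equivalent (α-oxo Rh-carbene from a sulfoxonium ylide).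
3. The sulfoxonium ylide comes from octacosanoic acid (C28) and dimethylsulfoxonium methylide, which supplies C3.
4. No protecting groups: the symmetric triphenol aldehyde supplies O1, 5-OH and 7-OH directly.

## Route

Step 1
Reactants: 1 octacosanoic acid
Product: 3 1-[dimethyl(oxo)-λ6-sulfanylidene]nonacosan-2-one (the dimethylsulfoxonium ylide C27H55–CO–CH=S(O)Me2), via octacosanoyl chloride 2 (not isolated)
Conditions: (i) SOCl2 (3 equiv), DMF (cat.), toluene, 75 °C, 2 h, then evaporate; (ii) Me3S(O)I (3 equiv), KOtBu (3 equiv), THF, reflux 2 h, cool to 0 °C, add crude 2 in warm THF, 0 °C to rt, 3 h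
Reagents that add atoms: trimethylsulfoxonium iodide, C[S+](C)(C)=O.[I-] (gives the CH=S(O)Me2 unit through its ylide); thionyl chloride, O=S(Cl)Cl (its Cl is carried only by intermediate 2)
Why: Acylation of the Corey–Chaykovsky sulfoxonium methylide by an acid chloride, in which a second equivalent of ylide deprotonates the acylated sulfoxonium salt to give the stabilised, isolable β-keto sulfoxonium ylide; the saturated chain is inert.

Step 2
Reactants: 3 1-[dimethyl(oxo)-λ6-sulfanylidene]nonacosan-2-one (1.0 equiv); 4 2,4,6-trihydroxybenzaldehyde (1.5 equiv)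
Product: 6 2-heptacosyl-5,7-dihydroxy-4H-chromen-4-one, via 1-(2,4,6-trihydroxyphenyl)triacontane-1,3-dione 5 (not isolated)
Conditions: [Cp*RhCl2]2 (4 mol %), AgSbF6 (16 mol %), PivOH (1 equiv), DCE–HFIP 4:1, sealed tube, 80 °C, 16 h, Ar; then TsOH·H2O (20 mol %), 80 °C, 1 h
Reagents that add atoms: none
Why: Rh(III)-catalysed formyl C–H activation/carbene-insertion annulation of a salicylaldehyde with a sulfoxonium ylide: the ortho-phenoxide directs Cp*Rh(III) into the formyl C–H bond to give a five-membered acyl-rhodacycle (acyl anion equivalent), 3 loses DMSO on rhodium to give an electrophilic α-oxo carbene (enolonium equivalent), migratory insertion forms C3–C4, protodemetalation releases diketone 5, and acid-catalysed cyclodehydration through the second ortho-OH closes the pyranone; no stereocentre is formed, and running the reaction on the unprotected triphenol is an extension of the usual substrate scope, made possible because the two ortho-OH groups of 4 are equivalent.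

## Compound list

1 | octacosanoic acid | CCCCCCCCCCCCCCCCCCCCCCCCCCCC(=O)O | starting material
2 | octacosanoyl chloride | CCCCCCCCCCCCCCCCCCCCCCCCCCCC(=O)Cl | intermediate
3 | 1-[dimethyl(oxo)-λ6-sulfanylidene]nonacosan-2-one | CCCCCCCCCCCCCCCCCCCCCCCCCCCC(=O)C=S(C)(C)=O | intermediate
4 | 2,4,6-trihydroxybenzaldehyde | O=Cc1c(O)cc(O)cc1O | starting material
5 | 1-(2,4,6-trihydroxyphenyl)triacontane-1,3-dione | CCCCCCCCCCCCCCCCCCCCCCCCCCCC(=O)CC(=O)c1c(O)cc(O)cc1O | intermediate
6 | 2-heptacosyl-5,7-dihydroxy-4H-chromen-4-one | CCCCCCCCCCCCCCCCCCCCCCCCCCCc1cc(=O)c2c(O)cc(O)cc2o1 | target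

## Step count and risks

Total step count: 2. Longest linear sequence: 2 (1 → 3 → 6).

The route has only two steps, so both are ranked; step 2 appears twice because it can fail in two independent ways.

Risk 1, step 2 (free 5-/7-OH groups). The acidic para-OH may protonate the ylide and lead to O-alkylation, the triphenol may bind the cationic rhodium, and 4 dissolves poorly. The fallback sets out from 3 and comes back at 6. Compound 3 is coupled under the same rhodium conditions (DCE alone) with commercial 2-hydroxy-4,6-dimethoxybenzaldehyde F1, which has only the directing OH free. This gives, through 1-(2-hydroxy-4,6-dimethoxyphenyl)triacontane-1,3-dione F2 formed in the flask, 2-heptacosyl-5,7-dimethoxy-4H-chromen-4-one F3. Both methyl ethers are then cleaved with BBr3 (6 equiv, CH2Cl2, −78 °C to reflux) to give 6. This adds one step and a protecting-group strategy.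

Risk 2, step 2 (carbene delivery from the ylide). Loss of DMSO from the waxy C29 ylide may need temperatures at which the electron-rich aldehyde deformylates or the protonated ylide is consumed unproductively. The fallback sets out from crude 2 and comes back at 5, and from there to 6. Compound 2 is treated with trimethylsilyldiazomethane (THF/MeCN, 0 °C) to give 1-diazononacosan-2-one F5. F5 is used in place of 3 with 4 and the same Cp*Rh(III) catalyst at 40–50 °C; loss of N2 gives the same α-oxo carbene under milder conditions. This is the less certain of the fallbacks, because acceptor-only diazoketones are less well behaved with Cp*Rh(III) than the ylide.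

Risk 3, step 1 (acylation of the ylide). The long-chain acid chloride can form a ketene with the basic ylide or acylate twice, and 1 and 2 dissolve poorly. The fallback sets out from 1 and comes back at 3. Compound 1 is esterified with 4-nitrophenol (DCC, DMAP, CH2Cl2/THF, 40 °C) to give crystalline 4-nitrophenyl octacosanoate F4, an acyl donor much less prone to ketene formation. F4 is then treated with dimethylsulfoxonium methylide (3 equiv, THF, rt to 50 °C) to give 3.

## Further compounds

F1 | step 2 | 2-hydroxy-4,6-dimethoxybenzaldehyde | COc1cc(O)c(C=O)c(OC)c1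
F2 | step 2 | 1-(2-hydroxy-4,6-dimethoxyphenyl)triacontane-1,3-dione | CCCCCCCCCCCCCCCCCCCCCCCCCCCC(=O)CC(=O)c1c(O)cc(OC)cc1OC
F3 | step 2 | 2-heptacosyl-5,7-dimethoxy-4H-chromen-4-one | CCCCCCCCCCCCCCCCCCCCCCCCCCCc1cc(=O)c2c(OC)cc(OC)cc2o1
F4 | step 1 | 4-nitrophenyl octacosanoate | CCCCCCCCCCCCCCCCCCCCCCCCCCCC(=O)Oc1ccc(cc1)[N+](=O)[O-]
F5 | step 2 | 1-diazononacosan-2-one | CCCCCCCCCCCCCCCCCCCCCCCCCCCC(=O)C=[N+]=[N-]
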